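The target readings in Thursday's flask climb quickly and then level off, and the question is what that levelling off is worth.

| flask | substrate | reagent | free catalyst | second catalyst | temperature | remark | time |
|---|---|---|---|---|---|---|---|
| Thursday's | 0.20 M | 0.19 M | 0.13 mM | 1 mM | −20 °C | the very flask that is asked about, followed so far |  |
| Wednesday's | 0.13 M | 0.19 M | 0.13 mM | 1 mM | −25 °C | run made earlier |  |
| flask | 0.20 M | 0.190 M | 0.13 mM | 1.0 mM | −20 °C |  | 4.0 h |

| run | time / min | target / % |
|---|---|---|
| Thursday's | 30.0 | 14.8 |
| Thursday's | 60.0 | 16.9 |
| Thursday's | 90.0 | 16.1 |
| Thursday's | 150 | 19.0 |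
| Thursday's | 180 | 16.7 |
| Thursday's | 240 | 17.3 |
| Wednesday's | 1.00 | 1.4 |
| Wednesday's | 1.33 | 4.9 |
| Wednesday's | 2.00 | 2.8 |
| Wednesday's | 3.00 | 5.3 |
| Wednesday's | 5.00 | 7.7 |
| Wednesday's | 8.00 | 8.9 |
| Wednesday's | 12.0 | 9.0 |

(standard deviation of a reading: 1 percentage point)

- target, in percent of the substrate first charged, at 4.0 h
- which option adds most target ("none" when 2 percentage points or less is all one gets) (noon / winter / summer / dusk / autumn / none)
- target present, with what was taken out counted in, in percent of the substrate first charged, after winter
- target present, with what was taken out counted in, in percent of the substrate first charged, after dusk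

- noon: at 4.0 h add free catalyst, 100% of the amount charged, then wait 4.0 h
- winter: at 4.0 h take out 90% of the target then present, then wait 4.0 h
- summer: at 4.0 h add reagent, 100% of the amount charged, then wait 4.0 h
- dusk: change nothing and wait 4.0 h more
- autumn: at 4.0 h raise the temperature by 20 K, then wait 4.0 h

- target taken out counts as made
- "the catalyst" is free catalyst with its forms; second catalyst is a second catalyst
- additions bring no volume worth counting

Read the runs as a ladder of times. On the first rung, Wednesday's flask, colder than Thursday's, shows target at 5.3% after 3.00 min and 9.0% after 12.0 min. On the next rung, Thursday's flask already shows 14.8% at 30.0 min. On the last rung, Thursday's readings from 60.0 min to 240 min rise by 0.4 percentage points, less than the scatter of 1 point. Their mean is 17.2%, and that is your number for 4.0 h.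

Now count what is left, not what is made. Take one reagent per target. In Thursday's flask, [reagent] starts less than [substrate], so on that count reagent is the limiting reagent. Thursday's readings then give 81.9% for paper reagent, the share of the reagent charge still present if target were its one consumer. So the levelling off can mean two things. Either that reagent still stands in Thursday's flask, or it went down a road that no reading shows. The target readings do not tell these apart, so you name no option until [reagent] is read.

The forecast takes the first meaning: “Substrate and reagent both remain in large excess, so neither has run out.” It gives 17.3% at 4.0 h, 17.5% after winter and 17.4% after dusk, and it names noon as best.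

The flask gives 18.0% at 4.0 h, 30.0% after winter and 18.4% after dusk. Best is autumn, which adds 19 points, while noon adds 0.41 points.

    substrate + free catalyst ⇌ free catalyst + intermediate (K = 0.120, k = 2600 M⁻¹ min⁻¹, Ea = 41.0 kJ mol⁻¹, ΔH = 20.0 kJ mol⁻¹)
    reagent + second catalyst + intermediate → second catalyst + target (k = 2600 M⁻² min⁻¹, Ea = 36.0 kJ mol⁻¹)
    substrate + reagent → uncatalysed product (k = 0.130 M⁻¹ min⁻¹, Ea = 50.0 kJ mol⁻¹)
    target ⇌ isomer of the product (K = 2.50, k = 0.380 min⁻¹, Ea = 70.0 kJ mol⁻¹, ΔH = −35.0 kJ mol⁻¹)
    (constants at −20 °C)

Hold paper reagent, 81.9%, against the flask: reagent left at 240 min is 3.1% of its charge, and free catalyst stands at 100% of its charge. Beside its target, the flask then holds 29.0% of uncatalysed product and 45.0% of isomer of the product, both in percent of the substrate charged. Now take the neighbour with 0.50 M of substrate, its other charges unchanged. Its target of 7.36% gives paper reagent of 80.6%. Its reagent at 240 min is 0% of its charge, with 55% of its substrate left.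

The runs are calculated from invented constants.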